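**Retrosynthetic overview**
1. The plan rests on ring B: C5 lies between the gem-dimethyl carbon C4 and C6, and C6 can be a ketone (later the C6=C7 alkene). The C4–C5 bond is therefore cut to a C5=C6 enol silane and a tertiary C4 cation on a chain from C10, and ring A closes last onto a ring B that already holds C8, C9 and C10.
2. Ring B is made first by an amine-catalysed Michael addition/aldol condensation of a β-ketoester that carries C1–C4 with a silyloxy enone (sets C8). Me2CuLi then brings in the C10 methyl, not the chain, because axial attack anti to the C8 group gives the needed C10 configuration; the enolate is trapped as the C5=C6 silyl ether.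
3. Ring A is made second by TiCl4 ionisation of the C4 methyl ether and closure onto C5; C5, which is α to the C6 ketone, is then equilibrated to the trans fusion.
4. Late stage: C6 ketone to C7 enol triflate to the C6=C7 alkene; C9 ester to vinyl; 9-BBN/Suzuki coupling with a (Z)-iodo-enoate (C12–C13); C17 oxidation; tert-butyl ester cleavage.
5. Stereocontrol: C8 by the catalyst, C10 by the substrate (anti to C8), C5 and C9 by equilibration next to carbonyl groups.

Key step: step 6

Assumption: the quinidine-derived primary amine is taken to give the (S)-configured C8 centre of adduct 9; if it prefers the other face, its quinine-derived pseudo-enantiomer is used instead.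

**Route**

Step 1
Reactants: 1 3-methoxy-3-methylbutan-1-ol
Product: 2 1-iodo-3-methoxy-3-methylbutane
Conditions: I2, PPh3, imidazole, CH2Cl2, 0 °C to rt
Reagents that add atoms: iodine, II
Why: Appel-type iodination, in which iodide displaces the alkoxyphosphonium ion of the primary alcohol in an SN2 step and the tertiary methyl ether is untouched.

Step 2
Reactants: 3 methyl acetoacetate; 2 1-iodo-3-methoxy-3-methylbutane
Product: 5 methyl 7-methoxy-7-methyl-3-oxooctanoate, via acetoacetate dianion 4 (not isolated)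
Conditions: NaH, THF, 0 °C; n-BuLi, 0 °C; then 2, 0 °C to rt; aq. NH4Cl
Reagents that add atoms: none
Why: Dianion alkylation of a β-ketoester, in which the terminal carbanion is the more nucleophilic site and displaces the primary iodide, placing C1–C4 with the C4 methoxy group on the future C10 ketone.

Step 3
Reactants: 6 (tert-butyldimethylsilyloxy)acetaldehyde; 7 1-(triphenylphosphoranylidene)propan-2-one
Product: 8 (3E)-5-[(tert-butyldimethylsilyl)oxy]pent-3-en-2-one
Conditions: CH2Cl2, rt
Reagents that add atoms: none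
Why: Wittig olefination with a stabilised ylide, which should give the E-enone.

Step 4
Reactants: 5 methyl 7-methoxy-7-methyl-3-oxooctanoate (1.5 equiv); 8 (3E)-5-[(tert-butyldimethylsilyl)oxy]pent-3-en-2-one
Product: 10 methyl (1R,6S)-6-{[(tert-butyldimethylsilyl)oxy]methyl}-2-(4-methoxy-4-methylpentyl)-4-oxocyclohex-2-ene-1-carboxylate, via 1,5-diketone Michael adduct 9 (not isolated)
Conditions: 9-amino-9-deoxyepiquinidine (20 mol %), PhCO2H (40 mol %), toluene, rt, then 50 °C
Reagents that add atoms: none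
Why: Iminium-ion Michael addition, in which the cinchona primary amine shields one face of the enone iminium ion and so sets C8, followed by enamine aldol condensation of the methyl ketone onto the C10 ketone (Robinson-type annulation); the labile C9 centre should settle trans to C8 and is in any case reset after ring closure.

Step 5
Reactants: 10 methyl (1R,6S)-6-{[(tert-butyldimethylsilyl)oxy]methyl}-2-(4-methoxy-4-methylpentyl)-4-oxocyclohex-2-ene-1-carboxylate
Product: 12 methyl (1R,2R,6S)-4-[(tert-butyldimethylsilyl)oxy]-6-{[(tert-butyldimethylsilyl)oxy]methyl}-2-(4-methoxy-4-methylpentyl)-2-methylcyclohex-3-ene-1-carboxylate, via lithium enolate 11 (not isolated)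
Conditions: Me2CuLi (from MeLi and CuI), Et2O, −78 to −20 °C; then TBSCl, Et3N, HMPA, THF, −78 °C to rt
Reagents that add atoms: lithium dimethylcuprate, [Li+].C[Cu-]C; tert-butyldimethylsilyl chloride, CC(C)(C)[Si](C)(C)Cl
Why: Cuprate conjugate addition with O-silylation of the regiodefined enolate: the cuprate should attack C10 axially on the half-chair that keeps the C8 and C9 groups equatorial, anti to the C8 silyloxymethyl group (the trans-3,5 preference of 5-substituted cyclohexenones), which sets C10 with the methyl trans to C17 and cis to the C9 ester.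

Step 6
Reactants: 12 methyl (1R,2R,6S)-4-[(tert-butyldimethylsilyl)oxy]-6-{[(tert-butyldimethylsilyl)oxy]methyl}-2-(4-methoxy-4-methylpentyl)-2-methylcyclohex-3-ene-1-carboxylate
Product: 14 methyl (1R,2S,4aR,8aR)-2-{[(tert-butyldimethylsilyl)oxy]methyl}-5,5,8a-trimethyl-4-oxodecahydronaphthalene-1-carboxylate, via C5-unassigned decalone 13 (not isolated)
Conditions: TiCl4 (2.5 equiv), 2,6-di-tert-butyl-4-methylpyridine (0.3 equiv), CH2Cl2 (0.01 M), −78 °C; aq. NaHCO3; then NaOMe (0.3 equiv), MeOH, rt to 50 °C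
Reagents that add atoms: none
Why: TiCl4 abstracts methoxide from the tertiary ether to give the C4 carbenium ion, nucleophilic C5 of the enol silane captures it, and chloride takes the silyl group from the resulting silyloxocarbenium ion to release the C6 ketone; the closest known reaction type is the Lewis acid-promoted α-tert-alkylation of silyl enol ethers by SN1-active tertiary halides and ethers, used here within one molecule. Ring A (C4, C3, C2, C1, C10, C5) closes in a 6-(enolexo)-exo-trig mode, the enol C5=C6 bond lying outside the new ring. C5 is the only new stereocentre: the stereoelectronically easiest closure, on the C5 face anti to the pseudo-axial C10 methyl, leads to the cis-fused ketone and the trans-fused one needs a twisted ring B, so the fusion of 13 is left open and NaOMe then equilibrates C5 through the C5=C6 enolate. The trans fusion should be favoured at equilibrium because the cis isomer must hold the quaternary C4 axial on ring B with one methyl pressed against C9 and H7, whereas in 14 C4, the C9 ester and the C8 side arm are all equatorial; C10 is thus the controlling element, and C9, also α to a carbonyl, stays at its stable configuration. The step needs C-alkylation at C5 to outrun proton loss from the cation and protodesilylation: the enol double bond is fixed at C5=C6 by step 5, the six-membered tether holds C4 next to C5, and low temperature, high dilution and the hindered pyridine as proton trap suppress the side paths. The ester and the primary silyl ether only bind TiCl4 and should survive at −78 °C.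

Step 7
Reactants: 14 methyl (1R,2S,4aR,8aR)-2-{[(tert-butyldimethylsilyl)oxy]methyl}-5,5,8a-trimethyl-4-oxodecahydronaphthalene-1-carboxylate
Product: 16 methyl (1R,2S,4aR,8aR)-2-{[(tert-butyldimethylsilyl)oxy]methyl}-5,5,8a-trimethyl-4-{[(trifluoromethyl)sulfonyl]oxy}-1,2,4a,5,6,7,8,8a-octahydronaphthalene-1-carboxylate, via potassium enolate 15 (not isolated)
Conditions: KN(SiMe3)2 (1.1 equiv), THF, −78 °C; then PhNTf2, −78 to 0 °C
Reagents that add atoms: N-phenylbis(trifluoromethanesulfonimide), O=S(=O)(N(c1ccccc1)S(=O)(=O)C(F)(F)F)C(F)(F)F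
Why: Kinetic enolisation and O-triflation: the hindered amide should remove a C7 methylene proton, because the C5 methine lies between two quaternary carbons and the ester α-proton is less acidic, and the enolate is sulfonylated on oxygen.

Step 8
Reactants: 16 methyl (1R,2S,4aR,8aR)-2-{[(tert-butyldimethylsilyl)oxy]methyl}-5,5,8a-trimethyl-4-{[(trifluoromethyl)sulfonyl]oxy}-1,2,4a,5,6,7,8,8a-octahydronaphthalene-1-carboxylate
Product: 17 methyl (1R,2S,4aR,8aR)-2-{[(tert-butyldimethylsilyl)oxy]methyl}-5,5,8a-trimethyl-1,2,4a,5,6,7,8,8a-octahydronaphthalene-1-carboxylate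
Conditions: Pd(OAc)2 (5 mol %), PPh3 (10 mol %), HCO2H, n-Bu3N, DMF, 60 °C
Reagents that add atoms: none
Why: Palladium-catalysed formate reduction of an enol triflate (oxidative addition to zerovalent palladium, formate exchange, loss of CO2, C–H reductive elimination), which leaves the C6=C7 alkene in place and touches no stereocentre.

Step 9
Reactants: 17 methyl (1R,2S,4aR,8aR)-2-{[(tert-butyldimethylsilyl)oxy]methyl}-5,5,8a-trimethyl-1,2,4a,5,6,7,8,8a-octahydronaphthalene-1-carboxylate
Product: 18 [(1R,2S,4aR,8aR)-2-{[(tert-butyldimethylsilyl)oxy]methyl}-5,5,8a-trimethyl-1,2,4a,5,6,7,8,8a-octahydronaphthalen-1-yl]methanol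
Conditions: i-Bu2AlH (3 equiv), CH2Cl2, −78 to 0 °C; aq. KNaC4H4O6 (tartrate)
Reagents that add atoms: none
Why: Aluminium hydride reduction of the hindered ester to the primary alcohol; the silyl ether and the ring alkene are inert.

Step 10
Reactants: 18 [(1R,2S,4aR,8aR)-2-{[(tert-butyldimethylsilyl)oxy]methyl}-5,5,8a-trimethyl-1,2,4a,5,6,7,8,8a-octahydronaphthalen-1-yl]methanol
Product: 19 (1R,2S,4aR,8aR)-2-{[(tert-butyldimethylsilyl)oxy]methyl}-5,5,8a-trimethyl-1,2,4a,5,6,7,8,8a-octahydronaphthalene-1-carbaldehyde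
Conditions: Dess–Martin periodinane, NaHCO3, CH2Cl2, 0 °C to rt
Reagents that add atoms: none
Why: Dess–Martin oxidation under buffered conditions should give the C11 aldehyde, whose C9 centre already has the stable equatorial configuration.

Step 11
Reactants: 19 (1R,2S,4aR,8aR)-2-{[(tert-butyldimethylsilyl)oxy]methyl}-5,5,8a-trimethyl-1,2,4a,5,6,7,8,8a-octahydronaphthalene-1-carbaldehyde
Product: 20 tert-butyl{[(1R,2S,4aR,8aS)-1-ethenyl-5,5,8a-trimethyl-1,2,4a,5,6,7,8,8a-octahydronaphthalen-2-yl]methoxy}dimethylsilane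
Conditions: Ph3PCH3Br, KOt-Bu, THF, 0 °C to rt
Reagents that add atoms: methyltriphenylphosphonium bromide, C[P+](c1ccccc1)(c1ccccc1)c1ccccc1.[Br-]
Why: Wittig methylenation with the small, reactive ylide, which should tolerate the neopentyl-type aldehyde.

Step 12
Reactants: 21 2-(prop-2-yn-1-yloxy)oxane (tetrahydropyranyl ether of propargyl alcohol, racemic)
Product: 23 tert-butyl 4-(oxan-2-yloxy)but-2-ynoate, via lithium acetylide 22 (not isolated)
Conditions: n-BuLi, THF, −78 °C; then Boc2O, −78 to 0 °C; aq. NH4Cl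
Reagents that add atoms: di-tert-butyl dicarbonate, CC(C)(C)OC(=O)OC(=O)OC(C)(C)C
Why: C-acylation of a lithium acetylide by the dicarbonate gives the tert-butyl ynoate directly.

Step 13
Reactants: 23 tert-butyl 4-(oxan-2-yloxy)but-2-ynoate
Product: 24 tert-butyl 4-hydroxybut-2-ynoate
Conditions: pyridinium p-toluenesulfonate (10 mol %), MeOH, 40 °C
Reagents that add atoms: none
Why: Acid-catalysed transacetalisation removes the tetrahydropyranyl group, and the tert-butyl ester should survive the weak acid.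

Step 14
Reactants: 24 tert-butyl 4-hydroxybut-2-ynoate
Product: 25 tert-butyl 4-acetoxybut-2-ynoate
Conditions: Ac2O, pyridine, DMAP (5 mol %), CH2Cl2, 0 °C to rt
Reagents that add atoms: acetic anhydride, CC(=O)OC(C)=O
Why: DMAP-catalysed acetylation of the primary alcohol.

Step 15
Reactants: 25 tert-butyl 4-acetoxybut-2-ynoate
Product: 26 tert-butyl (2Z)-4-acetoxy-3-iodobut-2-enoate
Conditions: NaI, AcOH, 60 °C
Reagents that add atoms: sodium iodide, [Na+].[I-]
Why: Conjugate hydroiodination of an ynoate: iodide adds to the β-carbon and the allenolate is protonated from the opposite side (anti addition), which places iodine cis to the ester (Z).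

Step 16
Reactants: 20 tert-butyl{[(1R,2S,4aR,8aS)-1-ethenyl-5,5,8a-trimethyl-1,2,4a,5,6,7,8,8a-octahydronaphthalen-2-yl]methoxy}dimethylsilane; 26 tert-butyl (2Z)-4-acetoxy-3-iodobut-2-enoate
Product: 28 tert-butyl (2E)-3-(acetoxymethyl)-5-[(1R,2S,4aR,8aS)-2-{[(tert-butyldimethylsilyl)oxy]methyl}-5,5,8a-trimethyl-1,2,4a,5,6,7,8,8a-octahydronaphthalen-1-yl]pent-2-enoate, via B-alkyl-9-BBN 27 (not isolated)
Conditions: 9-BBN, THF, 0 °C to rt; then 26, PdCl2(dppf) (5 mol %), AsPh3 (5 mol %), Cs2CO3, DMF/H2O, rt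
Reagents that add atoms: none
Why: Anti-Markovnikov hydroboration of the monosubstituted alkene only (the ring alkene is disubstituted and hindered), then B-alkyl Suzuki–Miyaura coupling with retention of the iodoalkene geometry, so that C12 ends cis to the ester (13E).

Step 17
Reactants: 28 tert-butyl (2E)-3-(acetoxymethyl)-5-[(1R,2S,4aR,8aS)-2-{[(tert-butyldimethylsilyl)oxy]methyl}-5,5,8a-trimethyl-1,2,4a,5,6,7,8,8a-octahydronaphthalen-1-yl]pent-2-enoate
Product: 29 tert-butyl (2E)-3-(acetoxymethyl)-5-[(1R,2S,4aR,8aS)-2-(hydroxymethyl)-5,5,8a-trimethyl-1,2,4a,5,6,7,8,8a-octahydronaphthalen-1-yl]pent-2-enoate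
Conditions: HF·pyridine, pyridine, THF, 0 °C to rt
Reagents that add atoms: none
Why: Fluoride-mediated cleavage of the primary silyl ether under buffered conditions that should spare the acetate and the tert-butyl ester.

Step 18
Reactants: 29 tert-butyl (2E)-3-(acetoxymethyl)-5-[(1R,2S,4aR,8aS)-2-(hydroxymethyl)-5,5,8a-trimethyl-1,2,4a,5,6,7,8,8a-octahydronaphthalen-1-yl]pent-2-enoate
Product: 31 (1R,2S,4aR,8aS)-1-[(3E)-3-(acetoxymethyl)-5-tert-butoxy-5-oxopent-3-en-1-yl]-5,5,8a-trimethyl-1,2,4a,5,6,7,8,8a-octahydronaphthalene-2-carboxylic acid, via C17 aldehyde 30 (not isolated)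
Conditions: TEMPO (20 mol %), PhI(OAc)2 (2.5 equiv), MeCN/H2O, rt
Reagents that add atoms: water, O
Why: Oxoammonium (TEMPO) oxidation of the primary alcohol through the aldehyde hydrate to the acid under near-neutral conditions, which should neither move the C6=C7 bond into conjugation nor disturb the equatorial C8 centre.

Step 19
Reactants: 31 (1R,2S,4aR,8aS)-1-[(3E)-3-(acetoxymethyl)-5-tert-butoxy-5-oxopent-3-en-1-yl]-5,5,8a-trimethyl-1,2,4a,5,6,7,8,8a-octahydronaphthalene-2-carboxylic acid
Product: 32 (1R,2S,4aR,8aS)-1-[(3E)-3-(acetoxymethyl)-4-carboxybut-3-en-1-yl]-5,5,8a-trimethyl-1,2,4a,5,6,7,8,8a-octahydronaphthalene-2-carboxylic acid (CNP0108723.1)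
Conditions: CF3CO2H, CH2Cl2, 0 °C to rt
Reagents that add atoms: none
Why: Acidolysis of the tert-butyl ester with loss of isobutene frees the C15 acid; the acetate, deactivated by the enoate, and the ring alkene should be stable to the acid.

**Compound list**
1 | 3-methoxy-3-methylbutan-1-ol | COC(C)(C)CCO | starting material
2 | 1-iodo-3-methoxy-3-methylbutane | COC(C)(C)CCI | intermediate
3 | methyl acetoacetate (methyl 3-oxobutanoate) | COC(=O)CC(C)=O | starting material
4 | sodium lithium dianion of methyl acetoacetate (not isolated) | C=C([O-])C=C([O-])OC.[Na+].[Li+] | intermediate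
5 | methyl 7-methoxy-7-methyl-3-oxooctanoate | COC(=O)CC(=O)CCCC(C)(C)OC | intermediate
6 | (tert-butyldimethylsilyloxy)acetaldehyde | CC(C)(C)[Si](C)(C)OCC=O | starting material
7 | 1-(triphenylphosphoranylidene)propan-2-one | CC(=O)C=P(c1ccccc1)(c1ccccc1)c1ccccc1 | starting material
8 | (3E)-5-[(tert-butyldimethylsilyl)oxy]pent-3-en-2-one | CC(=O)/C=C/CO[Si](C)(C)C(C)(C)C | intermediate
9 | methyl 2-[(2S)-1-[(tert-butyldimethylsilyl)oxy]-4-oxopentan-2-yl]-7-methoxy-7-methyl-3-oxooctanoate, both C2 epimers (not isolated) | COC(=O)C(C(=O)CCCC(C)(C)OC)[C@@H](CO[Si](C)(C)C(C)(C)C)CC(C)=O | intermediate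
10 | methyl (1R,6S)-6-{[(tert-butyldimethylsilyl)oxy]methyl}-2-(4-methoxy-4-methylpentyl)-4-oxocyclohex-2-ene-1-carboxylate | COC(=O)[C@@H]1[C@@H](CO[Si](C)(C)C(C)(C)C)CC(=O)C=C1CCCC(C)(C)OC | intermediate
11 | lithium C5=C6 enolate of the methyl adduct of 10 (not isolated) | COC(=O)[C@@H]1[C@@H](CO[Si](C)(C)C(C)(C)C)CC([O-])=C[C@@]1(C)CCCC(C)(C)OC.[Li+] | intermediate
12 | methyl (1R,2R,6S)-4-[(tert-butyldimethylsilyl)oxy]-6-{[(tert-butyldimethylsilyl)oxy]methyl}-2-(4-methoxy-4-methylpentyl)-2-methylcyclohex-3-ene-1-carboxylate | COC(=O)[C@@H]1[C@@H](CO[Si](C)(C)C(C)(C)C)CC(O[Si](C)(C)C(C)(C)C)=C[C@@]1(C)CCCC(C)(C)OC | intermediate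
13 | methyl (1R,2S,8aR)-2-{[(tert-butyldimethylsilyl)oxy]methyl}-5,5,8a-trimethyl-4-oxodecahydronaphthalene-1-carboxylate, ring-fusion carbon C4a (labdane C5) unassigned (not isolated) | COC(=O)[C@@H]1[C@@H](CO[Si](C)(C)C(C)(C)C)CC(=O)C2C(C)(C)CCC[C@@]12C | intermediate
14 | methyl (1R,2S,4aR,8aR)-2-{[(tert-butyldimethylsilyl)oxy]methyl}-5,5,8a-trimethyl-4-oxodecahydronaphthalene-1-carboxylate (trans-fused) | COC(=O)[C@@H]1[C@@H](CO[Si](C)(C)C(C)(C)C)CC(=O)[C@@H]2C(C)(C)CCC[C@@]12C | intermediate
15 | potassium C6=C7 enolate of 14 (not isolated) | COC(=O)[C@@H]1[C@@H](CO[Si](C)(C)C(C)(C)C)C=C([O-])[C@@H]2C(C)(C)CCC[C@@]12C.[K+] | intermediate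
16 | methyl (1R,2S,4aR,8aR)-2-{[(tert-butyldimethylsilyl)oxy]methyl}-5,5,8a-trimethyl-4-{[(trifluoromethyl)sulfonyl]oxy}-1,2,4a,5,6,7,8,8a-octahydronaphthalene-1-carboxylate | COC(=O)[C@@H]1[C@@H](CO[Si](C)(C)C(C)(C)C)C=C(OS(=O)(=O)C(F)(F)F)[C@@H]2C(C)(C)CCC[C@@]12C | intermediate
17 | methyl (1R,2S,4aR,8aR)-2-{[(tert-butyldimethylsilyl)oxy]methyl}-5,5,8a-trimethyl-1,2,4a,5,6,7,8,8a-octahydronaphthalene-1-carboxylate | COC(=O)[C@@H]1[C@@H](CO[Si](C)(C)C(C)(C)C)C=C[C@@H]2C(C)(C)CCC[C@@]12C | intermediate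
18 | [(1R,2S,4aR,8aR)-2-{[(tert-butyldimethylsilyl)oxy]methyl}-5,5,8a-trimethyl-1,2,4a,5,6,7,8,8a-octahydronaphthalen-1-yl]methanol | OC[C@@H]1[C@@H](CO[Si](C)(C)C(C)(C)C)C=C[C@@H]2C(C)(C)CCC[C@@]12C | intermediate
19 | (1R,2S,4aR,8aR)-2-{[(tert-butyldimethylsilyl)oxy]methyl}-5,5,8a-trimethyl-1,2,4a,5,6,7,8,8a-octahydronaphthalene-1-carbaldehyde | O=C[C@@H]1[C@@H](CO[Si](C)(C)C(C)(C)C)C=C[C@@H]2C(C)(C)CCC[C@@]12C | intermediate
20 | tert-butyl{[(1R,2S,4aR,8aS)-1-ethenyl-5,5,8a-trimethyl-1,2,4a,5,6,7,8,8a-octahydronaphthalen-2-yl]methoxy}dimethylsilane | C=C[C@@H]1[C@@H](CO[Si](C)(C)C(C)(C)C)C=C[C@@H]2C(C)(C)CCC[C@@]12C | intermediate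
21 | 2-(prop-2-yn-1-yloxy)oxane (racemic) | C#CCOC1CCCCO1 | starting material
22 | lithium acetylide of 21 (not isolated) | [Li+].[C-]#CCOC1CCCCO1 | intermediate
23 | tert-butyl 4-(oxan-2-yloxy)but-2-ynoate | CC(C)(C)OC(=O)C#CCOC1CCCCO1 | intermediate
24 | tert-butyl 4-hydroxybut-2-ynoate | CC(C)(C)OC(=O)C#CCO | intermediate
25 | tert-butyl 4-acetoxybut-2-ynoate | CC(=O)OCC#CC(=O)OC(C)(C)C | intermediate
26 | tert-butyl (2Z)-4-acetoxy-3-iodobut-2-enoate | CC(=O)OC/C(I)=C/C(=O)OC(C)(C)C | intermediate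
27 | 9-{2-[(1R,2S,4aR,8aS)-2-{[(tert-butyldimethylsilyl)oxy]methyl}-5,5,8a-trimethyl-1,2,4a,5,6,7,8,8a-octahydronaphthalen-1-yl]ethyl}-9-borabicyclo[3.3.1]nonane (not isolated) | C(C[C@@H]1[C@@H](CO[Si](C)(C)C(C)(C)C)C=C[C@@H]2C(C)(C)CCC[C@@]12C)B1C2CCCC1CCC2 | intermediate
28 | tert-butyl (2E)-3-(acetoxymethyl)-5-[(1R,2S,4aR,8aS)-2-{[(tert-butyldimethylsilyl)oxy]methyl}-5,5,8a-trimethyl-1,2,4a,5,6,7,8,8a-octahydronaphthalen-1-yl]pent-2-enoate | CC(=O)OC/C(=C/C(=O)OC(C)(C)C)CC[C@@H]1[C@@H](CO[Si](C)(C)C(C)(C)C)C=C[C@@H]2C(C)(C)CCC[C@@]12C | intermediate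
29 | tert-butyl (2E)-3-(acetoxymethyl)-5-[(1R,2S,4aR,8aS)-2-(hydroxymethyl)-5,5,8a-trimethyl-1,2,4a,5,6,7,8,8a-octahydronaphthalen-1-yl]pent-2-enoate | CC(=O)OC/C(=C/C(=O)OC(C)(C)C)CC[C@@H]1[C@@H](CO)C=C[C@@H]2C(C)(C)CCC[C@@]12C | intermediate
30 | tert-butyl (2E)-3-(acetoxymethyl)-5-[(1R,2S,4aR,8aS)-2-formyl-5,5,8a-trimethyl-1,2,4a,5,6,7,8,8a-octahydronaphthalen-1-yl]pent-2-enoate (not isolated) | CC(=O)OC/C(=C/C(=O)OC(C)(C)C)CC[C@@H]1[C@@H](C=O)C=C[C@@H]2C(C)(C)CCC[C@@]12C | intermediate
31 | (1R,2S,4aR,8aS)-1-[(3E)-3-(acetoxymethyl)-5-tert-butoxy-5-oxopent-3-en-1-yl]-5,5,8a-trimethyl-1,2,4a,5,6,7,8,8a-octahydronaphthalene-2-carboxylic acid | CC(=O)OC/C(=C/C(=O)OC(C)(C)C)CC[C@@H]1[C@@H](C(=O)O)C=C[C@@H]2C(C)(C)CCC[C@@]12C | intermediate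
32 | (1R,2S,4aR,8aS)-1-[(3E)-3-(acetoxymethyl)-4-carboxybut-3-en-1-yl]-5,5,8a-trimethyl-1,2,4a,5,6,7,8,8a-octahydronaphthalene-2-carboxylic acid (CNP0108723.1) | CC(=O)OC/C(=C/C(=O)O)CC[C@@H]1[C@@H](C(=O)O)C=C[C@@H]2C(C)(C)CCC[C@@]12C | target

**Step count**
Total: 19 steps. Longest linear sequence: 14 steps (steps 1, 2, 4–11, 16–19).

**Steps most likely to fail**

Step 6. The C4 cation may lose a proton to give an alkene, and the enol silane may lose its silyl group, before the C4–C5 bond forms; the closure may also stall at the hindered C5. The fallback sets out from methyl acetoacetate 3 and enone 8, replaces the carbenium ion by an oxocarbenium ion and brings in the second C4 methyl group afterwards. The dianion of 3 is alkylated with commercial 2-(2-bromoethyl)-2-methyl-1,3-dioxolane to methyl 6-(2-methyl-1,3-dioxolan-2-yl)-3-oxohexanoate F1. The conditions of steps 4 and 5 turn F1 and 8 into the cyclohexenone methyl (1R,6S)-6-{[(tert-butyldimethylsilyl)oxy]methyl}-2-[3-(2-methyl-1,3-dioxolan-2-yl)propyl]-4-oxocyclohex-2-ene-1-carboxylate F2 and then into the bis-silyl compound methyl (1R,2R,6S)-4-[(tert-butyldimethylsilyl)oxy]-6-{[(tert-butyldimethylsilyl)oxy]methyl}-2-methyl-2-[3-(2-methyl-1,3-dioxolan-2-yl)propyl]cyclohex-3-ene-1-carboxylate F3. TiCl4 in CH2Cl2 at −78 °C opens the ketal and the enol silane adds to the oxocarbenium ion (intramolecular Mukaiyama addition to a ketal), giving the hydroxyethoxy ketone methyl (1R,2S,8aR)-2-{[(tert-butyldimethylsilyl)oxy]methyl}-5-(2-hydroxyethoxy)-5,8a-dimethyl-4-oxodecahydronaphthalene-1-carboxylate F4. DBU eliminates ethylene glycol to the C4=C5 alkylidene ketone methyl (1R,2S,8aS)-2-{[(tert-butyldimethylsilyl)oxy]methyl}-5,8a-dimethyl-4-oxo-1,2,3,4,6,7,8,8a-octahydronaphthalene-1-carboxylate F5. Me2CuLi adds the second methyl group at C4, and NaOMe in MeOH equilibrates C5, which brings the route back at 14.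

Step 5. The cuprate may show poor or reversed facial selectivity at C10 (the C9 ester steering it to the face of the C8 group), or it may deprotonate C9 instead of adding. The fallback sets out from 3 and 8 and exchanges the roles of the two C10 substituents. Under the conditions of step 4, 3 and 8 give methyl (1R,6S)-6-{[(tert-butyldimethylsilyl)oxy]methyl}-2-methyl-4-oxocyclohex-2-ene-1-carboxylate F6. Commercial 5-chloropentan-2-one and MeMgBr give 5-chloro-2-methylpentan-2-ol F7, NaH/MeI gives its methyl ether 5-chloro-2-methoxy-2-methylpentane F8, and magnesium gives (4-methoxy-4-methylpentyl)magnesium chloride F9. Addition of F9 to F6 mediated by CuBr·SMe2, with TBSCl/HMPA trapping, then places the chain on the face that the methyl group took in step 5, which is the C10 configuration of 12, where the route is rejoined.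

Step 4. The adduct may add to a second enone, enantiopurity may erode through reversible Michael addition, or the aldol closure may go through the wrong carbonyl. The fallback sets out from ketoester 5 and aldehyde 6 and forms the C7–C8 bond in place of the C8–C9 bond. Knoevenagel condensation (piperidinium acetate) gives methyl 2-{2-[(tert-butyldimethylsilyl)oxy]ethylidene}-7-methoxy-7-methyl-3-oxooctanoate F10. An enamine-type asymmetric Michael addition of acetone (chiral primary amine–thiourea catalyst) then gives 9, and pyrrolidinium acetate closes 9 to 10, where the route is rejoined.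

**Further compounds**
F1 | step 6 | methyl 6-(2-methyl-1,3-dioxolan-2-yl)-3-oxohexanoate | COC(=O)CC(=O)CCCC1(C)OCCO1
F2 | step 6 | methyl (1R,6S)-6-{[(tert-butyldimethylsilyl)oxy]methyl}-2-[3-(2-methyl-1,3-dioxolan-2-yl)propyl]-4-oxocyclohex-2-ene-1-carboxylate | COC(=O)[C@@H]1[C@@H](CO[Si](C)(C)C(C)(C)C)CC(=O)C=C1CCCC2(C)OCCO2
F3 | step 6 | methyl (1R,2R,6S)-4-[(tert-butyldimethylsilyl)oxy]-6-{[(tert-butyldimethylsilyl)oxy]methyl}-2-methyl-2-[3-(2-methyl-1,3-dioxolan-2-yl)propyl]cyclohex-3-ene-1-carboxylate | COC(=O)[C@@H]1[C@@H](CO[Si](C)(C)C(C)(C)C)CC(O[Si](C)(C)C(C)(C)C)=C[C@@]1(C)CCCC2(C)OCCO2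
F4 | step 6 | methyl (1R,2S,8aR)-2-{[(tert-butyldimethylsilyl)oxy]methyl}-5-(2-hydroxyethoxy)-5,8a-dimethyl-4-oxodecahydronaphthalene-1-carboxylate (C4a and C5 unassigned) | COC(=O)[C@@H]1[C@@H](CO[Si](C)(C)C(C)(C)C)CC(=O)C2C(C)(OCCO)CCC[C@@]12C
F5 | step 6 | methyl (1R,2S,8aS)-2-{[(tert-butyldimethylsilyl)oxy]methyl}-5,8a-dimethyl-4-oxo-1,2,3,4,6,7,8,8a-octahydronaphthalene-1-carboxylate | COC(=O)[C@@H]1[C@@H](CO[Si](C)(C)C(C)(C)C)CC(=O)C2=C(C)CCC[C@@]12C
F6 | step 5 | methyl (1R,6S)-6-{[(tert-butyldimethylsilyl)oxy]methyl}-2-methyl-4-oxocyclohex-2-ene-1-carboxylate | COC(=O)[C@@H]1[C@@H](CO[Si](C)(C)C(C)(C)C)CC(=O)C=C1C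
F7 | step 5 | 5-chloro-2-methylpentan-2-ol | CC(C)(O)CCCCl
F8 | step 5 | 5-chloro-2-methoxy-2-methylpentane | COC(C)(C)CCCCl
F9 | step 5 | (4-methoxy-4-methylpentyl)magnesium chloride | COC(C)(C)CCC[Mg]Cl
F10 | step 4 | methyl 2-{2-[(tert-butyldimethylsilyl)oxy]ethylidene}-7-methoxy-7-methyl-3-oxooctanoate (E/Z mixture) | COC(=O)C(=CCO[Si](C)(C)C(C)(C)C)C(=O)CCCC(C)(C)OC
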